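**Plan**
Ring labels: A and D are the two 3-hydroxyphenyl rings, B is the central para-phenylene, C is the 1,2,4-trisubstituted ring.
Retrosynthesis: the three phenols are masked as methyl ethers; the benzylic CH2 on ring B (A–B bridge) is traced back to an aryl ketone; ring B is then cut at two C–C bonds into a 2-aryloxybuta-1,3-diene (carrying rings C and D) and a benzyl ethynyl ketone (carrying ring A).
Enabling feature: ring B is a benzene whose C1 bears the diaryl ether oxygen and whose C4 bears the CH2CH2 link to ring A, the 1,4 pattern that a 2-oxygenated butadiene and a monosubstituted ynone deliver.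
Forward: rings C and D are joined by olefination and hydrogenation (steps 1–2); the phenol becomes the diene via its acrylate (steps 3–4); the ynone is made from the arylacetic acid (steps 5–6); cycloaddition and dehydrogenation build ring B (steps 7–8); deoxygenation and demethylation finish (steps 9–10).
Stereochemistry: none has to be controlled; the E-alkene of 3 and the racemic carbinol 15 met on the way are both erased.

Key step: step 7

Remark: perrottetin E has no stereocenter and a freely rotating diaryl ether, so the "single enantiomer" is the achiral compound itself.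

**Step 1**
Reactants: 1 3-(benzyloxy)-4-methoxybenzaldehyde; 2 diethyl [(3-methoxyphenyl)methyl]phosphonate
Product: 3 (E)-2-(benzyloxy)-1-methoxy-4-[2-(3-methoxyphenyl)ethenyl]benzene
Conditions: KOtBu (1.2 equiv), THF, 0 °C; then 1, 0 °C to rt
Reagents that add atoms: none
Why: Horner–Wadsworth–Emmons olefination of an aromatic aldehyde with a benzylphosphonate anion should give the (E)-stilbene, whose geometry is irrelevant because the double bond is hydrogenated next.

**Step 2**
Reactants: 3 (E)-2-(benzyloxy)-1-methoxy-4-[2-(3-methoxyphenyl)ethenyl]benzene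
Product: 4 2-methoxy-5-[2-(3-methoxyphenyl)ethyl]phenol
Conditions: H2 (1 atm), 10% Pd/C, EtOAc/EtOH, rt
Reagents that add atoms: none
Why: Catalytic hydrogenation over Pd/C should saturate the stilbene and hydrogenolyse the benzyl ether in one operation, leaving the aryl methyl ethers untouched.

**Step 3**
Reactants: 4 2-methoxy-5-[2-(3-methoxyphenyl)ethyl]phenol; 5 acryloyl chloride
Product: 6 2-methoxy-5-[2-(3-methoxyphenyl)ethyl]phenyl prop-2-enoate
Conditions: Et3N (1.5 equiv), BHT (trace), CH2Cl2, 0 °C
Reagents that add atoms: none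
Why: O-Acylation of a phenol with an acid chloride and a tertiary amine (Schotten–Baumann-type esterification) is fast at 0 °C, and the phenol is the only nucleophile in 4.

**Step 4**
Reactants: 6 2-methoxy-5-[2-(3-methoxyphenyl)ethyl]phenyl prop-2-enoate
Product: 7 2-(buta-1,3-dien-2-yloxy)-1-methoxy-4-[2-(3-methoxyphenyl)ethyl]benzene
Conditions: Tebbe reagent (1.2 equiv, PhMe solution), pyridine (cat.), THF, −40 °C to rt; 15% aq. NaOH quench; basic alumina; stored cold over BHT
Reagents that add atoms: Tebbe reagent, C[Al-]1(C)C[Ti](C2C=CC=C2)(C2C=CC=C2)[Cl+]1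
Why: Tebbe methylenation converts esters, including aryl and α,β-unsaturated esters, into enol ethers by titanium methylidene [2+2] addition and cycloreversion, the acrylate C=C can only undergo degenerate methylene exchange, and the basic work-up protects the acid-labile 2-aryloxydiene.

**Step 5**
Reactants: 8 (3-methoxyphenyl)acetic acid
Product: 10 N-methoxy-2-(3-methoxyphenyl)-N-methylacetamide, via acyl imidazolide 9 (not isolated)
Conditions: CDI (1.1 equiv), CH2Cl2, rt, 1 h; then MeNH(OMe)·HCl (1.2 equiv), rt
Reagents that add atoms: N,O-dimethylhydroxylamine hydrochloride, CNOC.Cl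
Why: CDI activation of a carboxylic acid and aminolysis of the acyl imidazolide is a standard Weinreb amide synthesis, with the liberated imidazole acting as the base for the amine hydrochloride.

**Step 6**
Reactants: 10 N-methoxy-2-(3-methoxyphenyl)-N-methylacetamide; 11 ethynylmagnesium bromide
Product: 12 1-(3-methoxyphenyl)but-3-yn-2-one
Conditions: 11 (3 equiv, 0.5 M in THF), THF, 0 °C to rt; inverse quench into cold 1 M aq. NaHSO4/Et2O; used promptly
Reagents that add atoms: none
Why: In this Weinreb ketone synthesis N-methoxy chelation of magnesium should stop the acetylide addition at the ketone stage, and the cold acidic quench keeps the released amine protonated so that it cannot add to the ynone.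

**Step 7**
Reactants: 7 2-(buta-1,3-dien-2-yloxy)-1-methoxy-4-[2-(3-methoxyphenyl)ethyl]benzene; 12 1-(3-methoxyphenyl)but-3-yn-2-one
Product: 13 1-(4-{2-methoxy-5-[2-(3-methoxyphenyl)ethyl]phenoxy}cyclohexa-1,4-dien-1-yl)-2-(3-methoxyphenyl)ethan-1-one
Conditions: 12 (1.5 equiv), BHT (cat.), PhMe (1 M), 90 °C, sealed tube, Ar; rapid filtration through neutral alumina
Reagents that add atoms: none
Why: The electron-rich 2-aryloxydiene (HOMO) and the electron-poor terminal ynone (LUMO) should combine in a concerted, asynchronous, normal-demand [4+2] cycloaddition through the s-cis diene, which is easily reached because both diene termini are unsubstituted. The closest known reaction type is the thermal Diels–Alder reaction of 2-alkoxy- and 2-silyloxybuta-1,3-dienes with acetylenic ketones, which gives 1-acyl-4-oxycyclohexa-1,4-dienes. Ring B closes as a six-membered carbocycle by intermolecular [4+2] annulation, the diene CH2 attached to the oxygen-bearing carbon bonding to the ynone β-carbon and the other diene terminus to the α-carbon. No stereocenter is created. The step needs para rather than meta regiochemistry, which the oxygen lone pair secures by placing the largest HOMO coefficient on the CH2 next to C–OAr, matched with the largest LUMO coefficient at the unsubstituted ynone β-carbon. An alkyne dienophile is chosen so that the adduct is one dehydrogenation away from the arene.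

**Step 8**
Reactants: 13 1-(4-{2-methoxy-5-[2-(3-methoxyphenyl)ethyl]phenoxy}cyclohexa-1,4-dien-1-yl)-2-(3-methoxyphenyl)ethan-1-one
Product: 14 1-(4-{2-methoxy-5-[2-(3-methoxyphenyl)ethyl]phenoxy}phenyl)-2-(3-methoxyphenyl)ethan-1-one
Conditions: DDQ (1.1 equiv), PhMe, 0 °C to rt
Reagents that add atoms: none
Why: DDQ dehydrogenation of a 1,4-cyclohexadiene (hydride abstraction from a doubly allylic CH2, then proton loss) is driven by aromatization and should run at room temperature, well below what is needed to oxidize the bibenzyl or deoxybenzoin CH2 groups.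

**Step 9**
Reactants: 14 1-(4-{2-methoxy-5-[2-(3-methoxyphenyl)ethyl]phenoxy}phenyl)-2-(3-methoxyphenyl)ethan-1-one
Product: 16 1-methoxy-2-{4-[2-(3-methoxyphenyl)ethyl]phenoxy}-4-[2-(3-methoxyphenyl)ethyl]benzene (tri-O-methylperrottetin E), via benzylic carbinol 15 (not isolated)
Conditions: Et3SiH (4 equiv), CF3CO2H, CH2Cl2, rt to 40 °C
Reagents that add atoms: none
Why: Ionic hydrogenation with Et3SiH/CF3CO2H reduces aryl ketones to methylene through carbinol 15 and a benzylic cation, here stabilized by the para-aryloxy group, while ethers and arenes are inert and excess silane outruns Friedel–Crafts capture.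

**Step 10**
Reactants: 16 1-methoxy-2-{4-[2-(3-methoxyphenyl)ethyl]phenoxy}-4-[2-(3-methoxyphenyl)ethyl]benzene
Product: 17 perrottetin E, 2-{4-[2-(3-hydroxyphenyl)ethyl]phenoxy}-4-[2-(3-hydroxyphenyl)ethyl]phenol
Conditions: BBr3 (6 equiv, 1 M in CH2Cl2), CH2Cl2, −78 °C to rt; ice-water quench
Reagents that add atoms: none
Why: BBr3 cleavage of aryl methyl ethers (boron complexation, bromide attack at methyl) should remove all three methyl groups, while the diaryl ether has no sp3 C–O carbon and survives.

**Compound list**
1 | 3-(benzyloxy)-4-methoxybenzaldehyde | COc1ccc(C=O)cc1OCc1ccccc1 | starting material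
2 | diethyl [(3-methoxyphenyl)methyl]phosphonate | CCOP(=O)(Cc1cccc(OC)c1)OCC | starting material
3 | (E)-2-(benzyloxy)-1-methoxy-4-[2-(3-methoxyphenyl)ethenyl]benzene | COc1cccc(/C=C/c2ccc(OC)c(OCc3ccccc3)c2)c1 | intermediate
4 | 2-methoxy-5-[2-(3-methoxyphenyl)ethyl]phenol | COc1cccc(CCc2ccc(OC)c(O)c2)c1 | intermediate
5 | acryloyl chloride | C=CC(=O)Cl | starting material
6 | 2-methoxy-5-[2-(3-methoxyphenyl)ethyl]phenyl prop-2-enoate | C=CC(=O)Oc1cc(CCc2cccc(OC)c2)ccc1OC | intermediate
7 | 2-(buta-1,3-dien-2-yloxy)-1-methoxy-4-[2-(3-methoxyphenyl)ethyl]benzene | C=CC(=C)Oc1cc(CCc2cccc(OC)c2)ccc1OC | intermediate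
8 | (3-methoxyphenyl)acetic acid | COc1cccc(CC(=O)O)c1 | starting material
9 | 1-(1H-imidazol-1-yl)-2-(3-methoxyphenyl)ethan-1-one (acyl imidazolide) | COc1cccc(CC(=O)n2ccnc2)c1 | intermediate
10 | N-methoxy-2-(3-methoxyphenyl)-N-methylacetamide | COc1cccc(CC(=O)N(C)OC)c1 | intermediate
11 | ethynylmagnesium bromide | C#C[Mg]Br | starting material
12 | 1-(3-methoxyphenyl)but-3-yn-2-one | C#CC(=O)Cc1cccc(OC)c1 | intermediate
13 | 1-(4-{2-methoxy-5-[2-(3-methoxyphenyl)ethyl]phenoxy}cyclohexa-1,4-dien-1-yl)-2-(3-methoxyphenyl)ethan-1-one | COc1cccc(CC(=O)C2=CCC(Oc3cc(CCc4cccc(OC)c4)ccc3OC)=CC2)c1 | intermediate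
14 | 1-(4-{2-methoxy-5-[2-(3-methoxyphenyl)ethyl]phenoxy}phenyl)-2-(3-methoxyphenyl)ethan-1-one | COc1cccc(CC(=O)c2ccc(Oc3cc(CCc4cccc(OC)c4)ccc3OC)cc2)c1 | intermediate
15 | 1-(4-{2-methoxy-5-[2-(3-methoxyphenyl)ethyl]phenoxy}phenyl)-2-(3-methoxyphenyl)ethan-1-ol, racemic (benzylic carbinol) | COc1cccc(CC(O)c2ccc(Oc3cc(CCc4cccc(OC)c4)ccc3OC)cc2)c1 | intermediate
16 | 1-methoxy-2-{4-[2-(3-methoxyphenyl)ethyl]phenoxy}-4-[2-(3-methoxyphenyl)ethyl]benzene (tri-O-methylperrottetin E) | COc1cccc(CCc2ccc(Oc3cc(CCc4cccc(OC)c4)ccc3OC)cc2)c1 | intermediate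
17 | perrottetin E, 2-{4-[2-(3-hydroxyphenyl)ethyl]phenoxy}-4-[2-(3-hydroxyphenyl)ethyl]phenol | Oc1cccc(CCc2ccc(Oc3cc(CCc4cccc(O)c4)ccc3O)cc2)c1 | target

**Summary**
Total step count: 10.
Longest linear sequence: 8 steps (1, 2, 3, 4, 7, 8, 9, 10); the two-step ynone branch (5, 6) converges at step 7.

**Steps most likely to fail**

Step 7 (cycloaddition). The aryloxy group activates the diene less than an alkoxy or silyloxy group, so the cycloaddition may be slower than thermal decomposition or isomerization of the enolizable terminal ynone, and regiocontrol may erode at the temperature required. The fallback keeps the same [4+2] construction of ring B but uses a robust dienophile and attaches ring A afterwards. It sets out from diene 7, which with methyl propiolate (xylene, 110–130 °C, BHT) should give methyl 4-{2-methoxy-5-[2-(3-methoxyphenyl)ethyl]phenoxy}cyclohexa-1,4-diene-1-carboxylate F1. DDQ would aromatize this to methyl 4-{2-methoxy-5-[2-(3-methoxyphenyl)ethyl]phenoxy}benzoate F2. MeNH(OMe)·HCl with i-PrMgCl (THF, −20 °C) would convert the ester into N-methoxy-N-methyl-4-{2-methoxy-5-[2-(3-methoxyphenyl)ethyl]phenoxy}benzamide F3. Addition of (3-methoxybenzyl)magnesium chloride would then give ketone 14, where the route resumes at step 9.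

Step 4 (methylenation). The titanium methylidene may engage the diene product in metathesis-type oligomerization, or the Lewis-acidic aluminium residues may hydrolyze or polymerize the 2-aryloxydiene during work-up. The fallback builds the enol ether by elimination instead of carbonyl methylenation. It sets out from phenol 4, which would open 3,4-epoxybut-1-ene under Pd(0) catalysis (Pd2(dba)3 with a C2-symmetric DACH-derived diphosphine, racemic ligand sufficing, CH2Cl2, rt) at the internal allylic carbon to give racemic 2-{2-methoxy-5-[2-(3-methoxyphenyl)ethyl]phenoxy}but-3-en-1-ol F4. Appel iodination (I2, PPh3, imidazole) would give racemic 2-[(1-iodobut-3-en-2-yl)oxy]-1-methoxy-4-[2-(3-methoxyphenyl)ethyl]benzene F5. E2 elimination of HI with KOtBu (THF, 0 °C), removing the allylic proton on the oxygen-bearing carbon, would return diene 7.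

Step 6 (ynone formation). The liberated N,O-dimethylhydroxylamine may add to the ynone during quench, the benzyl ethynyl ketone may isomerize under basic conditions, or the Grignard reagent may enolize the arylacetamide. The fallback reaches the ynone by oxidation of a propargylic alcohol. It sets out from Weinreb amide 10, which DIBAL-H (THF, −78 °C) would reduce to (3-methoxyphenyl)acetaldehyde F6. Addition of ethynylmagnesium bromide 11 (THF, −78 to 0 °C) would give racemic 1-(3-methoxyphenyl)but-3-yn-2-ol F7. Dess–Martin periodinane buffered with NaHCO3 (CH2Cl2, 0 °C) would return ynone 12.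

**Further compounds**
F1 | step 7 | methyl 4-{2-methoxy-5-[2-(3-methoxyphenyl)ethyl]phenoxy}cyclohexa-1,4-diene-1-carboxylate | COC(=O)C1=CCC(Oc2cc(CCc3cccc(OC)c3)ccc2OC)=CC1
F2 | step 7 | methyl 4-{2-methoxy-5-[2-(3-methoxyphenyl)ethyl]phenoxy}benzoate | COC(=O)c1ccc(Oc2cc(CCc3cccc(OC)c3)ccc2OC)cc1
F3 | step 7 | N-methoxy-N-methyl-4-{2-methoxy-5-[2-(3-methoxyphenyl)ethyl]phenoxy}benzamide | CON(C)C(=O)c1ccc(Oc2cc(CCc3cccc(OC)c3)ccc2OC)cc1
F4 | step 4 | 2-{2-methoxy-5-[2-(3-methoxyphenyl)ethyl]phenoxy}but-3-en-1-ol, racemic | C=CC(CO)Oc1cc(CCc2cccc(OC)c2)ccc1OC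
F5 | step 4 | 2-[(1-iodobut-3-en-2-yl)oxy]-1-methoxy-4-[2-(3-methoxyphenyl)ethyl]benzene, racemic | C=CC(CI)Oc1cc(CCc2cccc(OC)c2)ccc1OC
F6 | step 6 | (3-methoxyphenyl)acetaldehyde | COc1cccc(CC=O)c1
F7 | step 6 | 1-(3-methoxyphenyl)but-3-yn-2-ol, racemic | C#CC(O)Cc1cccc(OC)c1
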